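## Retrosynthetic overview

1. Target 22 ⇒ α-methylene cis-lactone 19 (lactone opened to CO2Me and 8-OAc; C3 ester by acylation) ⇒ hydroxy lactone 14 ⇒ keto ester 12.
2. 12 ⇒ ene-dione 8 + methyl bromoacetate 9 (C7–C11 bond).
3. 8 ⇒ methylidene hydrindenone 6 by a one-carbon ring expansion: the quaternary C10 shifts from C8 to the exocyclic carbon (new C9–C10 bond, ring B).
4. 6 ⇒ (S)-ene-dione 5 ⇒ 2-methylcyclopentane-1,3-dione 1 + ethyl vinyl ketone 2 (amino-acid-mediated annulation sets C10).
5. Ring order: five-membered ring (bought) → ring A (annulation) → ring B (expansion of the five-membered ring) → temporary lactone ring, opened in the last step.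

Convention: from compound 8 on, eudesmane numbering is used (ring A = C1–C5, C10; ring B = C5–C10; C14 methyl on C10; C15 methyl on C4; side chain C11–C13 on C7). The target is the (3S,7R,8R,10R) isomer, with all four substituents on the face of the C10 methyl (β).

## Route

Step 1
Reactants: 1 2-methylcyclopentane-1,3-dione; 2 pent-1-en-3-one (ethyl vinyl ketone)
Product: 5 (7aS)-4,7a-dimethyl-2,3,7,7a-tetrahydro-1H-indene-1,5(6H)-dione, via triketone 3 (not isolated), via cis-fused ketol 4 (not isolated)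
Conditions: H2O, 60 °C; evaporate; (S)-phenylalanine (1.0 equiv, recovered), (1S)-(+)-camphor-10-sulfonic acid (0.5 equiv), DMF, 30 → 70 °C
Reagents that add atoms: none
Why: Michael addition of the 1,3-dione to the enone, then the amino-acid-mediated Hajos–Parrish–Eder–Sauer–Wiechert aldol condensation, in which the (S)-amino acid enamine selects one of the two enantiotopic ring carbonyls and sets the quaternary centre (later C10) as 7aS.

Step 2
Reactants: 5 (7aS)-4,7a-dimethyl-2,3,7,7a-tetrahydro-1H-indene-1,5(6H)-dione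
Product: 6 (7aR)-4,7a-dimethyl-1-methylidene-1,2,3,6,7,7a-hexahydro-5H-inden-5-one
Conditions: Ph3P+CH3 Br− (1.15 equiv), KOtBu (1.1 equiv), toluene, 0 → 20 °C
Reagents that add atoms: methyltriphenylphosphonium bromide, C[P+](c1ccccc1)(c1ccccc1)c1ccccc1.[Br-]
Why: Wittig methylenation of the saturated cyclopentanone, the tetrasubstituted 4-methyl enone being far less electrophilic and at most reversibly enolised, as in selective methylenations of Wieland–Miescher-type ene-diones; no stereocentre is touched (the descriptor changes only by priority).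

Step 3
Reactants: 6 (7aR)-4,7a-dimethyl-1-methylidene-1,2,3,6,7,7a-hexahydro-5H-inden-5-one
Product: 8 (4aR)-1,4a-dimethyl-4,4a,7,8-tetrahydronaphthalene-2,6(3H,5H)-dione, via methoxy iodane adduct 7 (not isolated)
Conditions: PhI(OH)OTs (1.1 equiv), MeOH–H2O (95:5), 0 → 20 °C; aq. NaHCO3
Reagents that add atoms: water, O
Why: Proposed new method: trivalent-iodine-mediated oxidative one-carbon ring expansion in which a fully substituted sp3 ring carbon migrates in the presence of an enone; PhI(OH)OTs adds to the exposed exocyclic CH2 (the enone C=C is electron-poor and tetrasubstituted), methanol caps the tertiary cation at C8, and the C8–C10 bond (the better σ-donor, and the one lying antiperiplanar to the bulky C–I bond) shifts to the CH2 carbon as iodobenzene leaves, giving a methoxy-oxocarbenium ion that water hydrolyses to the C8 ketone with retention at C10; the closest known reactions are the semipinacol/Tiffeneau–Demjanov-type ring expansions of benzo-fused methylenecycloalkanes with this reagent (aryl migration) and of methylenecycloalkanes with thallium trinitrate Tl(NO3)3.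

Step 4
Reactants: 8 (4aR)-1,4a-dimethyl-4,4a,7,8-tetrahydronaphthalene-2,6(3H,5H)-dione; 9 methyl bromoacetate
Product: 12 methyl 2-[(2R,4aR)-4a,8-dimethyl-3,7-dioxo-1,2,3,4,4a,5,6,7-octahydronaphthalen-2-yl]acetate, via pyrrolidine enamine 10 (not isolated), via alkylated iminium bromide 11 (not isolated)
Conditions: pyrrolidine (1.2 equiv), TsOH (cat.), benzene, reflux (Dean–Stark); 9 (1.1 equiv), MeCN, 60 °C; aq. NaOAc, 60 °C; K2CO3 (cat.), MeOH, 20 °C
Reagents that add atoms: none
Why: Stork enamine alkylation, in which pyrrolidine condenses with the unhindered saturated C8 ketone (the 4-methyl enone is disfavoured by A(1,3) strain in its dienamine), the enamine forms toward C7 away from quaternary C10, and hydrolysis with base equilibration places the new arm equatorial (7β, 7R).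

Step 5
Reactants: 12 methyl 2-[(2R,4aR)-4a,8-dimethyl-3,7-dioxo-1,2,3,4,4a,5,6,7-octahydronaphthalen-2-yl]acetate
Product: 14 (3S,7R,8R,10R)-3-hydroxy-13-noreudesm-4-en-12,8-olide, via diol ester 13 (not isolated)
Conditions: NaBH4 (1.2 equiv), CeCl3·7H2O (1.1 equiv), MeOH, −40 → 0 °C; PPTS (cat.), CH2Cl2, 20 °C
Reagents that add atoms: none
Why: Luche reduction of both carbonyls, hydride reaching C8 from the α-face opposite the 1,3-diaxial C10 methyl (axial 8β-OH, 8R) and C3 axially from the α-face (equatorial 3β-OH, 3S), after which the 8β-OH cis to the C7 arm lactonises and thereby distinguishes the two hydroxyls.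

Step 6
Reactants: 14 (3S,7R,8R,10R)-3-hydroxy-13-noreudesm-4-en-12,8-olide
Product: 17 (3S,7R,8R,10R)-3-hydroxyeudesma-4,11(13)-dien-12,8-olide, via Mannich base 15 (not isolated), via ammonium iodide 16 (not isolated)
Conditions: LiN(i-Pr)2 (2.3 equiv), THF, −78 °C; CH2=NMe2+ I− (2.0 equiv), −78 → 20 °C; MeI, MeOH, 20 °C; NaHCO3, CH2Cl2–H2O, 20 °C
Reagents that add atoms: N,N-dimethylmethyleneiminium iodide (Eschenmoser's salt), C=[N+](C)C.[I-]
Why: Lactone α-methylenation by Mannich reaction of the lithium enolate, quaternisation and Hofmann-type elimination, the free 3-OH being carried as its lithium alkoxide and no stereocentre of the product being affected.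

Step 7
Reactants: 17 (3S,7R,8R,10R)-3-hydroxyeudesma-4,11(13)-dien-12,8-olide; 18 (2E)-3-methylpent-2-enoic acid
Product: 19 (3S,7R,8R,10R)-3-[(2E)-3-methylpent-2-enoyloxy]eudesma-4,11(13)-dien-12,8-olide
Conditions: 18 (1.5 equiv), DCC (1.6 equiv), DMAP (0.2 equiv), CH2Cl2, 0 → 20 °C
Reagents that add atoms: none
Why: Steglich esterification of the only free hydroxyl with retention at C3, carbodiimide/DMAP activation without amine base avoiding deconjugation or E/Z scrambling of the β,β-disubstituted acyl group.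

Step 8
Reactants: 19 (3S,7R,8R,10R)-3-[(2E)-3-methylpent-2-enoyloxy]eudesma-4,11(13)-dien-12,8-olide
Product: 22 methyl (3S,7R,8R,10R)-8-acetoxy-3-[(2E)-3-methylpent-2-enoyloxy]eudesma-4,11(13)-dien-12-oate, via potassium carboxylate 20 (not isolated), via hydroxy ester 21 (not isolated)
Conditions: KOH (1.05 equiv), THF–H2O, 0 °C; evaporate; MeI (3 equiv), DMF, 20 °C; Ac2O (3 equiv), Et3N, DMAP (cat.), 0 → 20 °C
Reagents that add atoms: potassium hydroxide, [K+].[OH-]; iodomethane, CI; acetic anhydride, CC(=O)OC(C)=O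
Why: Chemoselective saponification of the α-methylene γ-lactone (far faster than the hindered β,β-disubstituted enoate), SN2 O-methylation of the carboxylate, and DMAP-catalysed acetylation of the freed axial 8β-OH before it can relactonise, with no stereocentre affected.

## Compound list

1 | 2-methylcyclopentane-1,3-dione | CC1C(=O)CCC1=O | starting material
2 | pent-1-en-3-one (ethyl vinyl ketone) | CCC(=O)C=C | starting material
3 | 2-methyl-2-(3-oxopentyl)cyclopentane-1,3-dione (triketone) | CCC(=O)CCC1(C)C(=O)CCC1=O | intermediate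
4 | (3aS,7aS)-3a-hydroxy-4,7a-dimethylhexahydro-1H-indene-1,5(4H)-dione (cis-fused ketol, C4 epimers) | CC1C(=O)CC[C@]2(C)C(=O)CC[C@]12O | intermediate
5 | (7aS)-4,7a-dimethyl-2,3,7,7a-tetrahydro-1H-indene-1,5(6H)-dione | CC1=C2CCC(=O)[C@@]2(C)CCC1=O | intermediate
6 | (7aR)-4,7a-dimethyl-1-methylidene-1,2,3,6,7,7a-hexahydro-5H-inden-5-one | CC1=C2CCC(=C)[C@@]2(C)CCC1=O | intermediate
7 | {[(7aS)-1-methoxy-4,7a-dimethyl-5-oxo-2,3,5,6,7,7a-hexahydro-1H-inden-1-yl]methyl}(phenyl)-λ3-iodanyl 4-methylbenzenesulfonate (C1 epimers) | CC1=C2CCC(OC)(CI(OS(=O)(=O)c3ccc(C)cc3)c3ccccc3)[C@@]2(C)CCC1=O | intermediate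
8 | (4aR)-1,4a-dimethyl-4,4a,7,8-tetrahydronaphthalene-2,6(3H,5H)-dione, i.e. (10R)-11,12,13-trinoreudesm-4-ene-3,8-dione | CC1=C2CCC(=O)C[C@@]2(C)CCC1=O | intermediate
9 | methyl bromoacetate | COC(=O)CBr | starting material
10 | (4aR)-1,4a-dimethyl-6-(pyrrolidin-1-yl)-4,4a,5,8-tetrahydronaphthalen-2(3H)-one (C7=C8 enamine) | CC1=C2CC=C(N3CCCC3)C[C@@]2(C)CCC1=O | intermediate
11 | 1-[(4aR)-7-(2-methoxy-2-oxoethyl)-1,4a-dimethyl-2-oxo-2,3,4,4a,7,8-hexahydronaphthalen-6(5H)-ylidene]pyrrolidin-1-ium bromide (C7 epimers) | COC(=O)CC1CC2=C(C)C(=O)CC[C@]2(C)CC1=[N+]3CCCC3.[Br-] | intermediate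
12 | methyl 2-[(2R,4aR)-4a,8-dimethyl-3,7-dioxo-1,2,3,4,4a,5,6,7-octahydronaphthalen-2-yl]acetate, i.e. methyl (7R,10R)-3,8-dioxo-13-noreudesm-4-en-12-oate | COC(=O)C[C@H]1CC2=C(C)C(=O)CC[C@]2(C)CC1=O | intermediate
13 | methyl (3S,7R,8R,10R)-3,8-dihydroxy-13-noreudesm-4-en-12-oate | COC(=O)C[C@H]1CC2=C(C)[C@@H](O)CC[C@]2(C)C[C@H]1O | intermediate
14 | (3S,7R,8R,10R)-3-hydroxy-13-noreudesm-4-en-12,8-olide (cis-fused γ-lactone, 3β-OH) | O=C1C[C@H]2CC3=C(C)[C@@H](O)CC[C@]3(C)C[C@H]2O1 | intermediate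
15 | (3S,7R,8R,10R)-13-(dimethylamino)-3-hydroxyeudesm-4-en-12,8-olide (C11 epimers) | CN(C)CC1[C@H]2CC3=C(C)[C@@H](O)CC[C@]3(C)C[C@H]2OC1=O | intermediate
16 | trimethylammonium iodide of 15 (C11 epimers) | C[N+](C)(C)CC1[C@H]2CC3=C(C)[C@@H](O)CC[C@]3(C)C[C@H]2OC1=O.[I-] | intermediate
17 | (3S,7R,8R,10R)-3-hydroxyeudesma-4,11(13)-dien-12,8-olide | C=C1[C@H]2CC3=C(C)[C@@H](O)CC[C@]3(C)C[C@H]2OC1=O | intermediate
18 | (2E)-3-methylpent-2-enoic acid | CC/C(C)=C/C(=O)O | starting material
19 | (3S,7R,8R,10R)-3-[(2E)-3-methylpent-2-enoyloxy]eudesma-4,11(13)-dien-12,8-olide | C=C1[C@H]2CC3=C(C)[C@@H](OC(=O)/C=C(\C)CC)CC[C@]3(C)C[C@H]2OC1=O | intermediate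
20 | potassium (3S,7R,8R,10R)-8-hydroxy-3-[(2E)-3-methylpent-2-enoyloxy]eudesma-4,11(13)-dien-12-oate | [K+].C=C(C(=O)[O-])[C@H]1CC2=C(C)[C@@H](OC(=O)/C=C(\C)CC)CC[C@]2(C)C[C@H]1O | intermediate
21 | methyl (3S,7R,8R,10R)-8-hydroxy-3-[(2E)-3-methylpent-2-enoyloxy]eudesma-4,11(13)-dien-12-oate | C=C(C(=O)OC)[C@H]1CC2=C(C)[C@@H](OC(=O)/C=C(\C)CC)CC[C@]2(C)C[C@H]1O | intermediate
22 | methyl (3S,7R,8R,10R)-8-acetoxy-3-[(2E)-3-methylpent-2-enoyloxy]eudesma-4,11(13)-dien-12-oate | C=C(C(=O)OC)[C@H]1CC2=C(C)[C@@H](OC(=O)/C=C(\C)CC)CC[C@]2(C)C[C@H]1OC(C)=O | target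

## Step count and risks

Total step count: 8. Longest linear sequence: 8 steps (fully linear from 1 and 2; 9 and 18 are bought).

The three steps most likely to fail:

**Step 3 (the new ring expansion).** The risk is that the CH2 carbon C7 shifts instead of quaternary C10, or that methanol displaces the iodane before any shift. The fallback uses known chemistry only, sets out from 2 and comes back at 8. The bought mono-ketal 3,3-dimethyl-1,5-dioxaspiro[5.5]undecan-9-one F1 is methylated (LiN(i-Pr)2, MeI, THF, −78 °C) to racemic 3,3,8-trimethyl-1,5-dioxaspiro[5.5]undecan-9-one F2. Condensation with (R)-1-phenylethylamine (toluene, Dean–Stark) gives the chiral imine F3. Its secondary enamine tautomer adds to 2 (d'Angelo deracemising Michael addition, THF, 20–40 °C) to give the alkylated imine F4. Aqueous acetic acid releases the amine and the (R)-diketone F5. NaOMe in MeOH closes ring A by aldol condensation to the neopentyl-glycol ketal enone F6, and 1 M HCl in acetone unveils dione 8. The (R)-amine is chosen because the (S)-amine is known to give the opposite, (R)-10-methyl-octalone series.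

**Step 4 (chemoselective C7 alkylation beside the enone).** The risk is that the enone also forms a dienamine and is alkylated, or that alkylation occurs at C9. The fallback sets out from 8 and comes back at 14 through 13. Noyori ketalisation ((Me3SiOCH2)2, Me3SiOTf cat., CH2Cl2, −78 °C), selective for the saturated carbonyl, gives the C8 ethylene ketal enone F7. Luche reduction gives the 3β-hydroxy ketal F8. PPTS in wet acetone removes the ketal to give the 3β-hydroxy-8-ketone F9, which has no enone left. Its dianion (LiN(i-Pr)2, 2.2 equiv, THF, −78 °C) is alkylated at the less hindered C7 with 9 and equilibrated (K2CO3, MeOH) to the 3β-hydroxy keto ester F10. NaBH4 (MeOH, −40 °C) then gives diol ester 13, which lactonises to 14.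

**Step 8 (lactone opening and acetylation).** The risk is that hydroxy ester 21 relactonises before the hindered axial 8β-OH is acetylated, or that some C3 ester is lost. The fallback reverses the order of the last two bond formations, so that no free hydroxy ester ever exists. It sets out from 20 and comes back at 22. The dry carboxylate 20 is deprotonated at O8 with KN(SiMe3)2 (1.0 equiv, THF, −78 °C) and the alkoxide is acetylated with acetyl chloride (1.05 equiv). Mild acidification (pH 4, 0 °C) gives the acetoxy acid F11, which cannot lactonise, and Me3SiCHN2 (MeOH–toluene, 0 °C) gives 22.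

## Further compounds

F1 | step 3 | 3,3-dimethyl-1,5-dioxaspiro[5.5]undecan-9-one | O=C1CCC2(CC1)OCC(C)(C)CO2
F2 | step 3 | 3,3,8-trimethyl-1,5-dioxaspiro[5.5]undecan-9-one (racemic) | CC1CC2(CCC1=O)OCC(C)(C)CO2
F3 | step 3 | (1R)-1-phenyl-N-(3,3,8-trimethyl-1,5-dioxaspiro[5.5]undecan-9-ylidene)ethanamine | C[C@@H](N=C1CCC2(CC1C)OCC(C)(C)CO2)c1ccccc1
F4 | step 3 | 1-[(8R)-3,3,8-trimethyl-9-{[(1R)-1-phenylethyl]imino}-1,5-dioxaspiro[5.5]undecan-8-yl]pentan-3-one | C[C@@H](N=C1CCC2(C[C@@]1(C)CCC(=O)CC)OCC(C)(C)CO2)c1ccccc1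
F5 | step 3 | (8R)-3,3,8-trimethyl-8-(3-oxopentyl)-1,5-dioxaspiro[5.5]undecan-9-one | CCC(=O)CC[C@]1(C)CC2(CCC1=O)OCC(C)(C)CO2
F6 | step 3 | C8 2,2-dimethylpropane-1,3-diyl ketal of dione 8 ((10R)-4-en-3-one) | CC1=C2CCC3(C[C@@]2(C)CCC1=O)OCC(C)(C)CO3
F7 | step 4 | C8 ethylene ketal of dione 8 ((10R)-4-en-3-one) | CC1=C2CCC3(C[C@@]2(C)CCC1=O)OCCO3
F8 | step 4 | (3S,10R)-3-hydroxy-11,12,13-trinoreudesm-4-en-8-one ethylene ketal | CC1=C2CCC3(C[C@@]2(C)CC[C@@H]1O)OCCO3
F9 | step 4 | (3S,10R)-3-hydroxy-11,12,13-trinoreudesm-4-en-8-one | CC1=C2CCC(=O)C[C@@]2(C)CC[C@@H]1O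
F10 | step 4 | methyl (3S,7R,10R)-3-hydroxy-8-oxo-13-noreudesm-4-en-12-oate | COC(=O)C[C@H]1CC2=C(C)[C@@H](O)CC[C@]2(C)CC1=O
F11 | step 8 | (3S,7R,8R,10R)-8-acetoxy-3-[(2E)-3-methylpent-2-enoyloxy]eudesma-4,11(13)-dien-12-oic acid | C=C(C(=O)O)[C@H]1CC2=C(C)[C@@H](OC(=O)/C=C(\C)CC)CC[C@]2(C)C[C@H]1OC(C)=O
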